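**Retrosynthetic overview**
- The target comes from 1,2-reduction of a (2E,4E)-2-alkyl-dienal. Its C13=C14 bond is made by Horner–Wadsworth–Emmons olefination of an α-keto acetal with a butenolide allylphosphonate; the 2E geometry is thermodynamic once the acetal is hydrolysed.
- Key C9–C11 bond: the α-keto acetal comes from the cis-decalin enol triflate and a ketone homoenolate (β-ketoalkyl–palladium from ring opening of 1-(dimethoxymethyl)cyclopropanol). This joins the former carbonyl carbon to the β-carbon of the new ketone.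
- The enol triflate comes from conjugate reduction/triflation of a cis-fused bicyclic enone; the gem-dimethyl group is completed by radical hydromethylation.
- Ring order: ring B is the ring of (S)-carvone. Ring A is closed second by ring-closing metathesis after two α′-alkylations (butenyl, then methyl anti to isopropenyl), which set the quaternary carbon and the cis fusion. The butenolide is bought as 4-bromofuran-2(5H)-one and attached by a Heck reaction.

Assumption: the SMILES is read literally, which makes the decalin cis-fused, (4aR,8aS), with the angular methyl and the ring-fusion H on the same face; labdane-type locants are used (ring fusion C5/C10, alkene C8=C9, side chain C11 to C16, CH2OH on C13).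

**Step 1**
Reactants: 1 (S)-carvone; 2 4-iodobut-1-ene
Product: 4 (5S,6R)-6-(but-3-en-1-yl)-2-methyl-5-(prop-1-en-2-yl)cyclohex-2-en-1-one, via lithium dienolate of carvone 3 (not isolated)
Conditions: LiN(i-Pr)2, THF, −78 °C; then 2, DMPU, −78 → 0 °C
Reagents that add atoms: none
Why: Kinetic α′-deprotonation gives the cross-conjugated lithium dienolate, whose SN2 C-alkylation (enolate alkylation) by the primary iodide occurs anti to the C-5 isopropenyl group, and the new C-6 centre is in any case erased by re-enolisation in step 2.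

**Step 2**
Reactants: 4 (5S,6R)-6-(but-3-en-1-yl)-2-methyl-5-(prop-1-en-2-yl)cyclohex-2-en-1-one
Product: 6 (5R,6S)-6-(but-3-en-1-yl)-2,6-dimethyl-5-(prop-1-en-2-yl)cyclohex-2-en-1-one, via lithium enolate of the butenyl ketone 5 (not isolated)
Conditions: LiN(i-Pr)2, THF, −78 °C; then MeI, −78 → 0 °C
Reagents that add atoms: iodomethane, CI
Why: The trisubstituted enolate is methylated (enolate alkylation) on the face opposite the pseudoaxial C-5 isopropenyl group, so methyl ends trans and the butenyl chain cis to isopropenyl, which fixes the quaternary carbon (later C-8a) with the relative configuration needed for a cis ring fusion.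

**Step 3**
Reactants: 6 (5R,6S)-6-(but-3-en-1-yl)-2,6-dimethyl-5-(prop-1-en-2-yl)cyclohex-2-en-1-one
Product: 7 (4aR,8aS)-2,5,8a-trimethyl-4a,7,8,8a-tetrahydronaphthalen-1(4H)-one
Conditions: second-generation Grubbs catalyst RuCl2(=CHPh)(PCy3)(H2IMes) (5 mol%), CH2Cl2, 40 °C
Reagents that add atoms: none
Why: Ring-closing olefin metathesis of the terminal butenyl alkene onto the 1,1-disubstituted isopropenyl alkene, held cis on ring B and helped by the quaternary centre, closes ring A as a trisubstituted cyclohexene that can only be cis-fused, with no stereocentre touched and the electron-poor enone alkene left alone.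

**Step 4**
Reactants: 7 (4aR,8aS)-2,5,8a-trimethyl-4a,7,8,8a-tetrahydronaphthalen-1(4H)-one
Product: 9 (4aR,8aS)-2,5,8a-trimethyl-3,4,4a,7,8,8a-hexahydronaphthalen-1-yl trifluoromethanesulfonate, via lithium enolate from conjugate reduction 8 (not isolated)
Conditions: LiBH(s-Bu)3, THF, −78 °C; then PhNTf2, −78 °C → rt
Reagents that add atoms: N-phenylbis(trifluoromethanesulfonimide), O=S(=O)(N(c1ccccc1)S(=O)(=O)C(F)(F)F)C(F)(F)F
Why: The hindered borohydride adds hydride 1,4 to the β-monosubstituted enone (1,2-attack is blocked by the α′-quaternary carbon) and the resulting tetrasubstituted enolate is O-sulfonylated by PhNTf2 (conjugate reduction–enolate trapping), which places the future C8=C9 double bond unambiguously.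

**Step 5**
Reactants: 9 (4aR,8aS)-2,5,8a-trimethyl-3,4,4a,7,8,8a-hexahydronaphthalen-1-yl trifluoromethanesulfonate
Product: 11 (4aR,8aS)-2,5,5,8a-tetramethyl-3,4,4a,5,6,7,8,8a-octahydronaphthalen-1-yl trifluoromethanesulfonate, via sulfonyl hydrazide adduct 10 (not isolated)
Conditions: Fe(acac)3 (30 mol%), PhSiH3, CH2=NNHSO2(n-C8H17), THF/MeOH, rt; then MeOH, 60 °C
Reagents that add atoms: N′-methylideneoctane-1-sulfonohydrazide (formaldehyde n-octylsulfonylhydrazone), C=NNS(=O)(=O)CCCCCCCC
Why: Iron-hydride hydrogen-atom transfer (MHAT, Markovnikov) to the electron-rich trisubstituted ring A alkene gives the tertiary radical, which adds to the C=N bond of the formaldehyde sulfonylhydrazone, and warming in methanol expels sulfinate and N2 from the hydrazide to leave the second methyl group (radical hydromethylation), the carbon becoming achiral CMe2 while the electron-poor tetrasubstituted enol triflate does not react.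

**Step 6**
Reactants: 12 methyl 2,2-dimethoxyacetate
Product: 13 1-(dimethoxymethyl)cyclopropan-1-ol
Conditions: EtMgBr (2.5 equiv), Ti(Oi-Pr)4 (20 mol%), Et2O, 0 °C → rt; aq. NH4Cl
Reagents that add atoms: ethylmagnesium bromide, CC[Mg]Br
Why: Kulinkovich cyclopropanation, in which the titanacyclopropane formed from EtMgBr and Ti(Oi-Pr)4 adds twice to the ester carbonyl as a 1,2-dicarbanion equivalent while the acetal is inert.

**Step 7 (key step)**
Reactants: 11 (4aR,8aS)-2,5,5,8a-tetramethyl-3,4,4a,5,6,7,8,8a-octahydronaphthalen-1-yl trifluoromethanesulfonate; 13 1-(dimethoxymethyl)cyclopropan-1-ol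
Product: 14 1,1-dimethoxy-4-[(4aR,8aS)-2,5,5,8a-tetramethyl-3,4,4a,5,6,7,8,8a-octahydronaphthalen-1-yl]butan-2-one
Conditions: Pd(OAc)2 (10 mol%), XPhos (20 mol%), Cs2CO3, toluene, 80 °C
Reagents that add atoms: none
Why: Proposed new method: zerovalent palladium inserts into the enol triflate C–O bond, the cyclopropoxide displaces triflate on palladium, strain-driven β-carbon elimination opens the ring to a β-ketoalkylpalladium species (a ketone homoenolate, so the β-carbon of the new ketone acts as the nucleophile toward the former carbonyl carbon C9) and reductive elimination, favoured over β-hydride elimination by the bulky biarylphosphine, forms the C9–C11 bond with the tetrasubstituted alkene fixed by the triflate and no stereocentre affected, the closest known reactions being the palladium-catalysed ring-opening arylation of cyclopropanols and the palladium-catalysed coupling of zinc ester homoenolates with enol triflates.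

**Step 8**
Reactants: 15 4-bromofuran-2(5H)-one; 16 diethyl prop-2-en-1-ylphosphonate
Product: 17 diethyl [(2E)-3-(5-oxo-2,5-dihydrofuran-3-yl)prop-2-en-1-yl]phosphonate
Conditions: Pd(OAc)2 (5 mol%), P(o-tol)3 (10 mol%), NaOAc, n-Bu4NCl, DMF, 70 °C
Reagents that add atoms: none
Why: Mizoroki–Heck reaction under phase-transfer (Jeffery) conditions: oxidative addition into the vinylic C–Br bond, insertion of the terminal alkene and β-hydride elimination toward the ring give the E alkene conjugated with the butenolide.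

**Step 9**
Reactants: 14 1,1-dimethoxy-4-[(4aR,8aS)-2,5,5,8a-tetramethyl-3,4,4a,5,6,7,8,8a-octahydronaphthalen-1-yl]butan-2-one; 17 diethyl [(2E)-3-(5-oxo-2,5-dihydrofuran-3-yl)prop-2-en-1-yl]phosphonate
Product: 20 (2E,4E)-5-(5-oxo-2,5-dihydrofuran-3-yl)-2-{2-[(4aR,8aS)-2,5,5,8a-tetramethyl-3,4,4a,5,6,7,8,8a-octahydronaphthalen-1-yl]ethyl}penta-2,4-dienal, via lithiated phosphonate 18 (not isolated), via triene dimethyl acetal 19 (not isolated)
Conditions: 17, LiN(SiMe3)2, THF, −78 °C; 14, −78 → 0 °C; then 1 M aq. HCl, rt; crude, I2 (cat.), CH2Cl2, rt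
Reagents that add atoms: water, O
Why: Horner–Wadsworth–Emmons olefination of the activated α-keto acetal by the phosphorus-bearing carbon of the vinylogous phosphonate anion forms C13=C14, acid hydrolysis then unmasks the 2-alkyl-2,4-dienal, and acid plus iodine equilibrate it to the thermodynamically preferred 2E,4E isomer (β-substituent anti to the formyl group), so the E/Z ratio of the olefination is not decisive.

**Step 10**
Reactants: 20 (2E,4E)-5-(5-oxo-2,5-dihydrofuran-3-yl)-2-{2-[(4aR,8aS)-2,5,5,8a-tetramethyl-3,4,4a,5,6,7,8,8a-octahydronaphthalen-1-yl]ethyl}penta-2,4-dienal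
Product: 21 4-[(1E,3E)-4-(hydroxymethyl)-6-[(4aR,8aS)-2,5,5,8a-tetramethyl-3,4,4a,5,6,7,8,8a-octahydronaphthalen-1-yl]hexa-1,3-dien-1-yl]furan-2(5H)-one
Conditions: NaBH4, CeCl3·7H2O, MeOH, −78 °C
Reagents that add atoms: none
Why: Luche reduction: the CeCl3-activated aldehyde is reduced 1,2 at low temperature faster than any conjugate or lactone reduction, giving the primary allylic alcohol without touching the butenolide or the alkene geometries.

**Compound list**
1 | (S)-carvone, (5S)-2-methyl-5-(prop-1-en-2-yl)cyclohex-2-en-1-one | CC1=CC[C@@H](CC1=O)C(C)=C | starting material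
2 | 4-iodobut-1-ene | C=CCCI | starting material
3 | lithium (3S)-6-methyl-3-(prop-1-en-2-yl)cyclohexa-1,5-dien-1-olate (kinetic dienolate of 1) | CC1=CC[C@H](C(C)=C)C=C1O[Li] | intermediate
4 | (5S,6R)-6-(but-3-en-1-yl)-2-methyl-5-(prop-1-en-2-yl)cyclohex-2-en-1-one (butenyl trans to isopropenyl) | CC1=CC[C@H](C(C)=C)[C@@H](CCC=C)C1=O | intermediate
5 | lithium (3R)-2-(but-3-en-1-yl)-6-methyl-3-(prop-1-en-2-yl)cyclohexa-1,5-dien-1-olate | CC1=CC[C@H](C(C)=C)C(CCC=C)=C1O[Li] | intermediate
6 | (5R,6S)-6-(but-3-en-1-yl)-2,6-dimethyl-5-(prop-1-en-2-yl)cyclohex-2-en-1-one (methyl trans, butenyl cis to isopropenyl) | CC1=CC[C@H](C(C)=C)[C@](C)(CCC=C)C1=O | intermediate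
7 | (4aR,8aS)-2,5,8a-trimethyl-4a,7,8,8a-tetrahydronaphthalen-1(4H)-one (cis-fused) | CC1=CC[C@@H]2C(C)=CCC[C@]2(C)C1=O | intermediate
8 | lithium (4aR,8aS)-2,5,8a-trimethyl-3,4,4a,7,8,8a-hexahydronaphthalen-1-olate | CC1=C(O[Li])[C@@]2(C)CCC=C(C)[C@H]2CC1 | intermediate
9 | (4aR,8aS)-2,5,8a-trimethyl-3,4,4a,7,8,8a-hexahydronaphthalen-1-yl trifluoromethanesulfonate | CC1=C(OS(=O)(=O)C(F)(F)F)[C@@]2(C)CCC=C(C)[C@H]2CC1 | intermediate
10 | (4aR,8aS)-5-{[2-(octylsulfonyl)hydrazinyl]methyl}-2,5,8a-trimethyl-3,4,4a,5,6,7,8,8a-octahydronaphthalen-1-yl trifluoromethanesulfonate (C-5 epimers, both converge) | CC1=C(OS(=O)(=O)C(F)(F)F)[C@@]2(C)CCCC(C)(CNNS(=O)(=O)CCCCCCCC)[C@H]2CC1 | intermediate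
11 | (4aR,8aS)-2,5,5,8a-tetramethyl-3,4,4a,5,6,7,8,8a-octahydronaphthalen-1-yl trifluoromethanesulfonate | CC1=C(OS(=O)(=O)C(F)(F)F)[C@@]2(C)CCCC(C)(C)[C@H]2CC1 | intermediate
12 | methyl 2,2-dimethoxyacetate | COC(OC)C(=O)OC | starting material
13 | 1-(dimethoxymethyl)cyclopropan-1-ol | COC(OC)C1(O)CC1 | intermediate
14 | 1,1-dimethoxy-4-[(4aR,8aS)-2,5,5,8a-tetramethyl-3,4,4a,5,6,7,8,8a-octahydronaphthalen-1-yl]butan-2-one | CC1=C(CCC(=O)C(OC)OC)[C@@]2(C)CCCC(C)(C)[C@H]2CC1 | intermediate
15 | 4-bromofuran-2(5H)-one | BrC1=CC(=O)OC1 | starting material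
16 | diethyl prop-2-en-1-ylphosphonate (diethyl allylphosphonate) | CCOP(=O)(CC=C)OCC | starting material
17 | diethyl [(2E)-3-(5-oxo-2,5-dihydrofuran-3-yl)prop-2-en-1-yl]phosphonate | CCOP(=O)(C/C=C/C1=CC(=O)OC1)OCC | intermediate
18 | lithium salt of the P-bearing carbanion of 17 | [Li+].CCOP(=O)(OCC)[CH-]/C=C/C1=CC(=O)OC1 | intermediate
19 | 4-[(1E,3E)-4-(dimethoxymethyl)-6-[(4aR,8aS)-2,5,5,8a-tetramethyl-3,4,4a,5,6,7,8,8a-octahydronaphthalen-1-yl]hexa-1,3-dien-1-yl]furan-2(5H)-one (formed together with its 3Z isomer) | CC1=C(CC/C(=C\C=C\C2=CC(=O)OC2)C(OC)OC)[C@@]2(C)CCCC(C)(C)[C@H]2CC1 | intermediate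
20 | (2E,4E)-5-(5-oxo-2,5-dihydrofuran-3-yl)-2-{2-[(4aR,8aS)-2,5,5,8a-tetramethyl-3,4,4a,5,6,7,8,8a-octahydronaphthalen-1-yl]ethyl}penta-2,4-dienal | CC1=C(CC/C(=C\C=C\C2=CC(=O)OC2)C=O)[C@@]2(C)CCCC(C)(C)[C@H]2CC1 | intermediate
21 | 4-[(1E,3E)-4-(hydroxymethyl)-6-[(4aR,8aS)-2,5,5,8a-tetramethyl-3,4,4a,5,6,7,8,8a-octahydronaphthalen-1-yl]hexa-1,3-dien-1-yl]furan-2(5H)-one (CNP0232848.3) | CC1=C(CC/C(=C\C=C\C2=CC(=O)OC2)CO)[C@@]2(C)CCCC(C)(C)[C@H]2CC1 | target

**Step count**
Total steps: 10. Longest linear sequence: 8 (steps 1, 2, 3, 4, 5, 7, 9, 10); steps 6 and 8 make the two side-chain reagents.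

**Steps most likely to fail, with fallbacks**

Step 7 is the riskiest. The enol triflate is tetrasubstituted and sits next to a quaternary carbon, so β-hydride elimination of the homoenolate or triflate hydrolysis may win. The fallback sets out from 11 and comes back at 20. Commercial 4,4-diethoxybut-1-ene is hydroborated with 9-BBN (THF, rt) to the B-alkyl borane 9-(4,4-diethoxybutyl)-9-borabicyclo[3.3.1]nonane F1. F1 is coupled with 11 in a B-alkyl Suzuki–Miyaura reaction (PdCl2(dppf), K3PO4, DMF/THF/H2O, 60 °C) to the diethyl acetal F2. Hydrolysis (1 M aq. HCl, THF) gives the butanal F3. Separately, a Heck reaction of 15 with acrolein (Pd(OAc)2, NaOAc, n-Bu4NCl, DMF, 50 °C) gives (2E)-3-(5-oxo-2,5-dihydrofuran-3-yl)prop-2-enal F4. Amine-catalysed cross-aldol condensation of F3 with F4 (pyrrolidine, PhCO2H, toluene, rt → 50 °C) gives the thermodynamic 2E dienal 20 directly. Steps 6, 8 and 9 are then not needed.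

Step 9 is the second risk. A doubly vinylogous phosphonate anion must attack a ketone through its α-carbon, and the butenolide CH2 is also acidic. The fallback sets out from 14 and comes back at 19. Allylmagnesium bromide is added to the ketone of 14 (THF, −78 °C) to give the tertiary homoallylic alcohol F5. The butenolide is attached by Heck reaction of the terminal alkene with 15 (Pd(OAc)2, NaOAc, n-Bu4NCl, DMF, 70 °C) to give the hydroxy acetal F6. Dehydration with Burgess reagent (benzene, 50 °C) toward the doubly activated C14–H gives the triene acetal 19, which is hydrolysed and equilibrated as in step 9.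

Step 5 is the third risk. The hydromethylation must form a quaternary carbon next to the ring fusion and must leave the enol triflate alone. The fallback sets out from 7 and comes back at 11. Simmons–Smith cyclopropanation (Et2Zn, CH2I2, CH2Cl2, 0 °C) of the electron-rich ring A alkene gives the cyclopropane-fused enone F7. Hydrogenolysis (H2, PtO2, AcOH) opens the less hindered cyclopropane bond to the gem-dimethyl group and saturates the enone, giving the saturated ketone F8 (C-2 epimers). KN(SiMe3)2 then PhNTf2 (THF, −78 °C) enolises the only α-position that carries hydrogen and gives 11.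

**Further compounds**
F1 | step 7 | 9-(4,4-diethoxybutyl)-9-borabicyclo[3.3.1]nonane | CCOC(CCCB1C2CCCC1CCC2)OCC
F2 | step 7 | (4aR,8aS)-1-(4,4-diethoxybutyl)-2,5,5,8a-tetramethyl-3,4,4a,5,6,7,8,8a-octahydronaphthalene | CC1=C(CCCC(OCC)OCC)[C@@]2(C)CCCC(C)(C)[C@H]2CC1
F3 | step 7 | 4-[(4aR,8aS)-2,5,5,8a-tetramethyl-3,4,4a,5,6,7,8,8a-octahydronaphthalen-1-yl]butanal | CC1=C(CCCC=O)[C@@]2(C)CCCC(C)(C)[C@H]2CC1
F4 | step 7 | (2E)-3-(5-oxo-2,5-dihydrofuran-3-yl)prop-2-enal | O=C/C=C/C1=CC(=O)OC1
F5 | step 9 | 3-(dimethoxymethyl)-1-[(4aR,8aS)-2,5,5,8a-tetramethyl-3,4,4a,5,6,7,8,8a-octahydronaphthalen-1-yl]hex-5-en-3-ol (C-3 epimers, both converge) | CC1=C(CCC(O)(CC=C)C(OC)OC)[C@@]2(C)CCCC(C)(C)[C@H]2CC1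
F6 | step 9 | 4-[(1E)-4-(dimethoxymethyl)-4-hydroxy-6-[(4aR,8aS)-2,5,5,8a-tetramethyl-3,4,4a,5,6,7,8,8a-octahydronaphthalen-1-yl]hex-1-en-1-yl]furan-2(5H)-one | CC1=C(CCC(O)(C/C=C/C2=CC(=O)OC2)C(OC)OC)[C@@]2(C)CCCC(C)(C)[C@H]2CC1
F7 | step 5 | 5,6-cyclopropanated derivative of 7, (4aR,8aS)-2,5,8a-trimethyl-5,6-methano-4a,5,6,7,8,8a-hexahydronaphthalen-1(4H)-one (cyclopropane face not specified) | CC1=CC[C@@H]2C3(C)CC3CC[C@]2(C)C1=O
F8 | step 5 | (4aR,8aS)-2,5,5,8a-tetramethyloctahydronaphthalen-1(2H)-one (C-2 epimers) | CC1CC[C@@H]2C(C)(C)CCC[C@]2(C)C1=O
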